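## Retrosynthetic overview

1. The tetrahydrofuran is the only ring in the target and is closed last, by forming the benzylic C2–O1 bond: dehydrative cycloetherification of acyclic triol 9. This step also sets C2.
2. Triol 9 comes from a trans-selective aldol of (S)-β-veratryl-γ-butyrolactone 6 with 3,4,5-trimethoxybenzaldehyde 7 (sets C3), with the lactone reduced in the same flask.
3. Lactone 6 comes from Stobbe half-ester 3 by asymmetric hydrogenation (sets C4), then ester-selective reduction and lactonisation.
4. Half-ester 3 comes from veratraldehyde 1 and dimethyl succinate 2.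
5. Ring order: a temporary γ-lactone (step 3) is opened again in step 4, and the tetrahydrofuran is formed in step 5.

Assumption: the catalyst antipode named in step 2 is the one expected to give the drawn configuration; it is confirmed on a first small run (chiral HPLC of 6) and the mirror-image catalyst is used if not. The matched IDPi enantiomer for step 5 is fixed in a first small run (d.r. of 10) and the route is written for it.

## Route

Step 1
Reactants: 1 3,4-dimethoxybenzaldehyde; 2 dimethyl succinate
Product: 3 (E)-4-(3,4-dimethoxyphenyl)-3-(methoxycarbonyl)but-3-enoic acid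
Conditions: NaOMe (2.2 equiv), MeOH, reflux, 6 h; then 2 M HCl
Reagents that add atoms: none
Why: Stobbe condensation: succinate enolate aldol addition, lactonisation to the paraconate and E1cB ring opening give the E half-ester, with the free acid on the CH2 arm and the ester on the alkene carbon.

Step 2
Reactants: 3 (E)-4-(3,4-dimethoxyphenyl)-3-(methoxycarbonyl)but-3-enoic acid
Product: 4 (3S)-4-(3,4-dimethoxyphenyl)-3-(methoxycarbonyl)butanoic acid
Conditions: H2 (5 bar), [Rh(cod)2]BF4 (0.5 mol%), (R,R)-Et-DuPhos (0.55 mol%), NaOMe (10 mol%), MeOH, 25 °C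
Reagents that add atoms: none
Why: Rh-catalysed asymmetric hydrogenation of an itaconate-type half-ester: the chelated alkene is reduced on one face inside the C2-symmetric bisphospholane pocket, which sets the S centre that becomes C4 of the target.

Step 3
Reactants: 4 (3S)-4-(3,4-dimethoxyphenyl)-3-(methoxycarbonyl)butanoic acid
Product: 6 (4S)-4-(3,4-dimethoxybenzyl)dihydrofuran-2(3H)-one, via hydroxy acid 5 (not isolated)
Conditions: KOH (1.0 equiv), EtOH, 0 °C; CaCl2 (2 equiv), NaBH4 (4 equiv), EtOH, −10 °C → rt; then 3 M HCl, rt
Reagents that add atoms: none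
Why: Chemoselective hydride reduction: Ca(BH4)2 formed in the flask reduces the methyl ester but not the potassium carboxylate, and acidification closes the γ-lactone (lactonisation); the stereocentre is not touched and is no longer α to a carbonyl afterwards.

Step 4
Reactants: 6 (4S)-4-(3,4-dimethoxybenzyl)dihydrofuran-2(3H)-one; 7 3,4,5-trimethoxybenzaldehyde
Product: 9 (2S,3S)-2-(3,4-dimethoxybenzyl)-3-[hydroxy(3,4,5-trimethoxyphenyl)methyl]butane-1,4-diol, via aldol lactone 8 (not isolated)
Conditions: LiN(iPr)2 (1.1 equiv), THF, −78 °C; 7 (1.05 equiv), −78 °C, 1 h; then LiAlH4 (2.5 equiv), −78 → 0 °C; H2O, 15% NaOH, H2O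
Reagents that add atoms: none
Why: Directed aldol addition followed by hydride reduction: the lithium enolate of 6 adds to 7 on the face anti to the C4 benzyl group (trans lactone, sets C3 of the target), the carbinol centre forms as an epimer mixture that step 5 erases, and LiAlH4 reduces the lactone aldolate to the triol before retro-aldol can occur.

Step 5
Reactants: 9 (2S,3S)-2-(3,4-dimethoxybenzyl)-3-[hydroxy(3,4,5-trimethoxyphenyl)methyl]butane-1,4-diol
Product: 10 [(2R,3S,4S)-4-(3,4-dimethoxybenzyl)-2-(3,4,5-trimethoxyphenyl)tetrahydrofuran-3-yl]methanol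
Conditions: IDPi acid HN[P(=NSO2CF3)(3,3'-Ar2-1,1'-binaphthyl-2,2'-diolate)]2, Ar = 3,5-(CF3)2C6H3 (5 mol%; matched enantiomer), 5 Å molecular sieves, CHCl3, −20 °C
Reagents that add atoms: none
Why: Proposed new method: a confined chiral imidodiphosphorimidate acid ionises both carbinol epimers of 9 to one 3,4,5-trimethoxybenzylic cation held as a contact ion pair, and the anion-bound C1 hydroxyl closes the five-membered ring (C–O bond) on the face that puts the aryl group trans to the C3 hydroxymethyl group, so that catalyst control adds to the substrate's own trans preference and fixes C2 as R under kinetic conditions. The oxetane from the other primary hydroxyl is strained and disfavoured, and the low temperature and tight anion pocket should hold back the six-membered Friedel–Crafts closure onto the veratryl ring. The closest known reaction types are IDPi-catalysed intramolecular hydroalkoxylation of alkenols (cation and chiral anion captured by a tethered hydroxyl) and achiral sulfonic acid SN1 cycloetherification of lignan triols; a stereoconvergent, chiral-acid-controlled dehydrative closure of an unprotected, non-phenolic triol of this kind has not been shown.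

## Compound list

1 | 3,4-dimethoxybenzaldehyde (veratraldehyde) | COc1ccc(C=O)cc1OC | starting material
2 | dimethyl succinate | COC(=O)CCC(=O)OC | starting material
3 | (E)-4-(3,4-dimethoxyphenyl)-3-(methoxycarbonyl)but-3-enoic acid | COC(=O)/C(=C/c1ccc(OC)c(OC)c1)CC(=O)O | intermediate
4 | (3S)-4-(3,4-dimethoxyphenyl)-3-(methoxycarbonyl)butanoic acid | COc1ccc(C[C@@H](CC(=O)O)C(=O)OC)cc1OC | intermediate
5 | (3S)-4-(3,4-dimethoxyphenyl)-3-(hydroxymethyl)butanoic acid (carboxylate salt in the flask) | COc1ccc(C[C@@H](CC(=O)O)CO)cc1OC | intermediate (not isolated)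
6 | (4S)-4-(3,4-dimethoxybenzyl)dihydrofuran-2(3H)-one | COc1ccc(C[C@@H]2COC(=O)C2)cc1OC | intermediate
7 | 3,4,5-trimethoxybenzaldehyde | COc1cc(C=O)cc(OC)c1OC | starting material
8 | (3R,4S)-4-(3,4-dimethoxybenzyl)-3-[hydroxy(3,4,5-trimethoxyphenyl)methyl]dihydrofuran-2(3H)-one (lithium alkoxide in the flask, both carbinol epimers) | COc1ccc(C[C@@H]2COC(=O)[C@H]2C(O)c3cc(OC)c(OC)c(OC)c3)cc1OC | intermediate (not isolated)
9 | (2S,3S)-2-(3,4-dimethoxybenzyl)-3-[hydroxy(3,4,5-trimethoxyphenyl)methyl]butane-1,4-diol (both carbinol epimers) | COc1ccc(C[C@H](CO)[C@@H](CO)C(O)c2cc(OC)c(OC)c(OC)c2)cc1OC | intermediate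
10 | [(2R,3S,4S)-4-(3,4-dimethoxybenzyl)-2-(3,4,5-trimethoxyphenyl)tetrahydrofuran-3-yl]methanol (aryl trans to CH2OH, CH2OH cis to the benzyl group) | COc1ccc(C[C@@H]2CO[C@@H](c3cc(OC)c(OC)c(OC)c3)[C@@H]2CO)cc1OC | target

## Step count and risks

Total steps: 5. Longest linear sequence: 5 (1 + 2 → 3 → 4 → 6 → 9 → 10; aldehyde 7 enters in step 4).

**Step 5 (the proposed new ring closure).** It may fail through catalyst inhibition by the three hydroxyl groups and the water released, through a weak catalyst effect on the trans:cis ratio, or through Friedel–Crafts closure to the aryltetralin. The fallback sets out from triol 9 and gives up catalyst control for the known substrate-controlled closure of lignan triols: (1S)-10-camphorsulfonic acid (10 mol%) in CH2Cl2 at 0 °C gives 10 by the classical SN1 cycloetherification. The minor C2 epimer [(2S,3S,4S)-4-(3,4-dimethoxybenzyl)-2-(3,4,5-trimethoxyphenyl)tetrahydrofuran-3-yl]methanol F1 is separated by chromatography and put back into the same acid, where reversible ionisation of its benzylic C2–O bond moves it to the more stable 2,3-trans isomer. The fallback returns to the route at 10.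

**Step 4 (one-flask aldol and reduction).** Retro-aldol before reduction, incomplete trans selectivity, or a triol contaminated with 3,4,5-trimethoxybenzyl alcohol could lower the yield. The fallback sets out from lactone 6 and replaces the aldol by a Claisen-type C-acylation: LiN(SiMe3)2 (2.1 equiv) and 3,4,5-trimethoxybenzoyl chloride in THF at −78 °C give the keto lactone (3R,4S)-4-(3,4-dimethoxybenzyl)-3-(3,4,5-trimethoxybenzoyl)dihydrofuran-2(3H)-one F2. Its doubly activated C3 equilibrates to the trans isomer. NaBH4 in MeOH at 0 °C then reduces the ketone to aldol lactone 8, which is isolated here, and LiAlH4 in THF reduces 8 to triol 9. The fallback returns to the route at 8 and continues to 9.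

**Step 2 (asymmetric hydrogenation).** The enantiomeric purity of the whole route rests on this step; a low ee on the E/Z mixture or the wrong ligand hand would carry through. The fallback sets out from half-ester 3 and replaces asymmetric catalysis by classical resolution. H2 (1 bar) over Pd/C in MeOH gives the racemic half-ester rac-4-(3,4-dimethoxyphenyl)-3-(methoxycarbonyl)butanoic acid F3. Crystallisation with 1-phenylethylamine (enantiomer chosen to crystallise with the (3S) acid) from iPrOH/EtOAc gives the salt 1-phenylethylammonium (3S)-4-(3,4-dimethoxyphenyl)-3-(methoxycarbonyl)butanoate F4. 1 M HCl then liberates 4, where the fallback returns to the route.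

## Further compounds

F1 | step 5 | [(2S,3S,4S)-4-(3,4-dimethoxybenzyl)-2-(3,4,5-trimethoxyphenyl)tetrahydrofuran-3-yl]methanol | COc1ccc(C[C@@H]2CO[C@H](c3cc(OC)c(OC)c(OC)c3)[C@@H]2CO)cc1OC
F2 | step 4 | (3R,4S)-4-(3,4-dimethoxybenzyl)-3-(3,4,5-trimethoxybenzoyl)dihydrofuran-2(3H)-one | COc1ccc(C[C@@H]2COC(=O)[C@H]2C(=O)c3cc(OC)c(OC)c(OC)c3)cc1OC
F3 | step 2 | rac-4-(3,4-dimethoxyphenyl)-3-(methoxycarbonyl)butanoic acid | COc1ccc(CC(CC(=O)O)C(=O)OC)cc1OC
F4 | step 2 | 1-phenylethylammonium (3S)-4-(3,4-dimethoxyphenyl)-3-(methoxycarbonyl)butanoate (one amine enantiomer, its stereocentre left unspecified in the SMILES) | COc1ccc(C[C@@H](CC(=O)[O-])C(=O)OC)cc1OC.CC([NH3+])c1ccccc1
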